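Start from what holds still: in the earlier runs starting material and product add up to about the whole charge, as in the west run at 6.00 h, where 47 % and 53 % stand. So take each unit of product as one unit of starting material and one of partner gone, and treat partner, never read, as the limiting reagent at 0.70 equiv.

the same everywhere: starting material 0.050 M
- north-west: partner 0.70 equiv; precatalyst 1 mol%; run made earlier
- south-west: partner 0.70 equiv; precatalyst 1.4 mol%; run made earlier
- west: partner 0.70 equiv; precatalyst 1.5 mol%; run made earlier
- birch: partner 0.700 equiv; precatalyst 1.2 mol%; time 6.0 h
- oak: partner 0.700 equiv; precatalyst 1.6 mol%; time 6.0 h

| run | time / h | catalyst intermediate C / % | product / % | starting material / % | catalyst intermediate A / % |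
|---|---|---|---|---|---|
| north-west | 0.500 | 1 | 1 | 96 | 1 |
| north-west | 1.50 | 0 | 12 | 87 | 2 |
| north-west | 3.00 | 0 | 21 | 76 | 1 |
| north-west | 4.00 | 0 | 28 | 67 | 1 |
| north-west | 6.00 | 1 | 40 | 59 | 2 |
| south-west | 0.500 | 0 | 6 | 94 | 1 |
| south-west | 1.50 | 0 | 17 | 80 | 1 |
| south-west | 3.00 | 1 | 30 | 66 | 1 |
| south-west | 4.00 | 0 | 38 | 60 | 5 |
| south-west | 6.00 | 0 | 47 | 50 | 2 |
| west | 0.500 | 0 | 6 | 93 | 3 |
| west | 0.833 | 0 | 10 | 90 | 0 |
| west | 1.50 | 1 | 15 | 82 | 0 |
| west | 3.00 | 4 | 34 | 71 | 0 |
| west | 6.00 | 4 | 53 | 47 | 3 |

(readings scatter by 1.5 percentage points)

* which of these there is most of at the end, counted by the starting material in it, birch (catalyst intermediate A / product / starting material / catalyst intermediate C)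
* which of these there is most of at the end, counted by the starting material in it, oak (catalyst intermediate A / product / starting material / catalyst intermediate C)
* how much there is at the end of the one of these that leads, in percent of the starting material charged: birch
* how much there is at the end of the one of these that leads, in percent of the starting material charged: oak



Now go down the time scales, fastest first. Catalyst intermediate C mostly reads zero within the scatter, so count it as used up about as fast as it forms. Catalyst intermediate A reads 1 % in the north-west run at 3.00 h, against a loading of 1 mol%, so take it as the likely resting state. Next look at the hours. In the south-west run the product rate from 4.00 h to 6.00 h reads, within the scatter, a fraction 0.397 of the rate up to 1.50 h. Between those spans the span average of partner, reckoned from the product, falls to a fraction 0.447 and that of starting material, as read, to 0.611. The rate reading stands nearer to partner, so read the south-west flask, as a working estimate, as pseudo-first-order in partner, with the catalyst as a multiplier.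

Define the partner exponent 0.862: the logarithm of charged over remaining partner at 6.00 h, per 1 mol% of precatalyst, averaged over the earlier runs. By my reckoning birch keeps a fraction 0.355 of its partner, giving product 45.1 % and starting material 54.9 %. Oak keeps 0.252, giving product 52.4 %. Oak's partner half-life, so reckoned, of 3.02 h is shorter than the time, the last rung.

The forecast, which holds that “the rate is close to first order in catalyst”, names starting material at 55 % (51 % to 58 %) for birch and product at 54 % (50 % to 59 %) for oak. It fits its decay to starting material, and for oak its figure stands above mine.

Birch ends at 53.8 % starting material and oak at 52.5 % product, inside the forecast's ranges.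

    starting material + free catalyst → catalyst intermediate A (k = 18.0 /M/min)
    partner + catalyst intermediate A ⇌ catalyst intermediate B (K = 57.0 /M, k = 6.60 /M/min)
    catalyst intermediate B → released group + catalyst intermediate C (k = 29.0 /min)
    catalyst intermediate C → free catalyst + product (k = 1.60 /min)
    partner + precatalyst → free catalyst + spent reagent (k = 4.20 /M/min)

Oak keeps 23 % of its partner, where the exponent gave 25.2 %. To make such a forecast wrong, change the partner charge: take oak with 0.170 equiv. At the same loading the exponent keeps the same fraction of partner and gives product 12.7 %; that flask gives product 12.4 %, with starting material leading at 86 %.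

All runs stem from a simulated flask on assumed constants; the scatter is artificial.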